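Retrosynthesis: the five benzyl groups and two bromine atoms are removed first. Ring C'' is then cut at C4''–C4a'' (Friedel–Crafts acylation) and at O1''–C8a'' (aryne O–H insertion), which takes out ring A'' and leaves a syn β-hydroxy ester.
Enabling feature: O1''–C2''–C3''–C4''(=O) of ring C'' is a β-oxy carbonyl (aldol) array, so these four atoms can be closed to a cis oxetan-2-one that holds the epimerisable 2'',3''-cis pair. Cutting its C2''–C3'' and acyl C4''–O bonds gives a flavanon-3-ylketene and an aryl aldehyde.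
The ketene precursor, the 2,3-trans flavanone-3-acetyl chloride, is cut at C3–C3'' (diazoacetate homologation of the enol silane) and at C2–C1' (conjugate arylation of 5,7-bis(benzyloxy)chromone).
Forward order: ring A is bought, ring C closes as a chromone, ring B is added, C3''/C4'' are attached, the temporary β-lactone forms and is opened, ring A'' is attached to O1'', and ring C'' closes last.
Stereochemistry: C2 comes from a chiral rhodium catalyst. C3 comes from attack anti to the C2 aryl group (also the thermodynamic trans isomer). C2'' and C3'' come from O-silylquinine in the cycloaddition, and no later step breaks C2''–O or enolises C3''.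
Ring B'' carries two bromines beside its benzyloxy group; they make the aldehyde more electrophilic, suppress ionisation at C2'' in the lactone and in acid, and leave in the final hydrogenolysis.

Key step: step 8

Numbering and assumption: flavanone numbering is used, with the anisyl unit unprimed and the hydroxyphenyl unit double-primed; the (R)-bisphosphine is taken to give 2R and the quinine-derived catalyst the (3R,4R) lactone, by analogy with the usual sense of induction of both catalyst families, and the antipodal ligand or the quinidine-derived pseudoenantiomer would be used if this proved wrong.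

Step 1
Reactants: 1 2',4',6'-trihydroxyacetophenone
Product: 2 1-[2,4-bis(benzyloxy)-6-hydroxyphenyl]ethanone
Conditions: BnBr (2.1 equiv), K2CO3 (2.2 equiv), DMF, 60 °C
Reagents that add atoms: benzyl bromide, BrCc1ccccc1
Why: Williamson etherification in which the hydroxyl group hydrogen-bonded to the acetyl carbonyl is the least reactive and should stay free when two equivalents of halide are used.

Step 2
Reactants: 2 1-[2,4-bis(benzyloxy)-6-hydroxyphenyl]ethanone
Product: 4 5,7-bis(benzyloxy)-4H-chromen-4-one, via enaminone 3 (not isolated)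
Conditions: Me2NCH(OMe)2, toluene, 100 °C; evaporate; conc. HCl, CH2Cl2, 40 °C
Reagents that add atoms: N,N-dimethylformamide dimethyl acetal, COC(OC)N(C)C
Why: Enaminone route to 2,3-unsubstituted chromones, in which condensation at the acetyl methyl group is followed by acid-induced addition–elimination of the free phenol with loss of dimethylamine.

Step 3
Reactants: 4 5,7-bis(benzyloxy)-4H-chromen-4-one; 5 4-methoxyphenylboronic acid
Product: 6 (2R)-5,7-bis(benzyloxy)-2-(4-methoxyphenyl)chroman-4-one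
Conditions: [Rh(OH)(cod)]2 (1.5 mol %), (R)-(6,6'-dimethoxybiphenyl-2,2'-diyl)bis[bis(3,4,5-trifluorophenyl)phosphine] (3.3 mol %), 5 (3 equiv), toluene/H2O 10:1, 25 °C
Reagents that add atoms: none
Why: Hayashi–Miyaura asymmetric 1,4-addition of an arylboronic acid to a chromone, where the electron-poor biaryl bisphosphine allows a base-free run at room temperature (no ring opening, no second addition) and its chiral pocket sets C2 as R.

Step 4
Reactants: 6 (2R)-5,7-bis(benzyloxy)-2-(4-methoxyphenyl)chroman-4-one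
Product: 7 (2R)-5,7-bis(benzyloxy)-4-[(tert-butyldimethylsilyl)oxy]-2-(4-methoxyphenyl)-2H-chromene
Conditions: TBSOTf (1.3 equiv), Et3N (2 equiv), CH2Cl2, 0 °C
Reagents that add atoms: tert-butyldimethylsilyl trifluoromethanesulfonate, CC(C)(C)[Si](C)(C)OS(=O)(=O)C(F)(F)F
Why: Soft enolisation (silyl triflate and tertiary amine) gives the enol silane without forming a metal enolate, so β-elimination of the ring oxygen and loss of the C2 configuration are avoided.

Step 5
Reactants: 7 (2R)-5,7-bis(benzyloxy)-4-[(tert-butyldimethylsilyl)oxy]-2-(4-methoxyphenyl)-2H-chromene; 8 tert-butyl diazoacetate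
Product: 11 [(2R,3S)-5,7-bis(benzyloxy)-2-(4-methoxyphenyl)-4-oxochroman-3-yl]acetic acid, via siloxycyclopropane 9 (not isolated), via tert-butyl ester 10 (not isolated)
Conditions: 8 (2 equiv, syringe pump), Rh2(OAc)4 (1 mol %), CH2Cl2, rt; then CF3CO2H (CH2Cl2/CF3CO2H 4:1), 0 °C to rt
Reagents that add atoms: none
Why: Siloxycyclopropane route to γ-keto esters, in which carbenoid cyclopropanation of the enol silane on the face anti to the C2 aryl group forms C3–C3'' and sets C3 as S (trans), and acid then opens the donor–acceptor cyclopropane at its C4–CH bond and removes the tert-butyl group.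

Step 6
Reactants: 11 [(2R,3S)-5,7-bis(benzyloxy)-2-(4-methoxyphenyl)-4-oxochroman-3-yl]acetic acid
Product: 12 [(2R,3S)-5,7-bis(benzyloxy)-2-(4-methoxyphenyl)-4-oxochroman-3-yl]acetyl chloride
Conditions: 1-chloro-N,N,2-trimethylprop-1-en-1-amine (1.2 equiv), CH2Cl2, 0 °C; used at once without purification
Reagents that add atoms: 1-chloro-N,N,2-trimethylprop-1-en-1-amine, CC(C)=C(Cl)N(C)C
Why: Acid chloride formation with an α-chloroenamine is neutral and releases no HCl, which limits cyclisation of this γ-keto acyl chloride onto the C4 carbonyl and leaves C2 and C3 untouched.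

Step 7
Reactants: 13 3,5-dibromo-4-hydroxybenzaldehyde
Product: 14 4-(benzyloxy)-3,5-dibromobenzaldehyde
Conditions: BnBr (1.2 equiv), K2CO3 (1.5 equiv), DMF, 60 °C
Reagents that add atoms: benzyl bromide, BrCc1ccccc1
Why: Williamson etherification of an acidic, fully ionised phenol.

Step 8
Reactants: 12 [(2R,3S)-5,7-bis(benzyloxy)-2-(4-methoxyphenyl)-4-oxochroman-3-yl]acetyl chloride; 14 4-(benzyloxy)-3,5-dibromobenzaldehyde
Product: 16 (3R,4R)-4-[4-(benzyloxy)-3,5-dibromophenyl]-3-[(2R,3S)-5,7-bis(benzyloxy)-2-(4-methoxyphenyl)-4-oxochroman-3-yl]oxetan-2-one, via ketene 15 (not isolated)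
Conditions: O-trimethylsilylquinine (20 mol %), LiClO4 (2 equiv), iPr2NEt (2.5 equiv), 14 (2 equiv), CH2Cl2/Et2O 2:1, −78 °C; 12 in CH2Cl2 added over 4 h; then −40 °C
Reagents that add atoms: none
Why: iPr2NEt dehydrochlorinates 12 to ketene 15, whose central carbon is attacked by the quinuclidine nitrogen from the side remote from the flavanonyl group to give the Z acylammonium enolate; this adds to the Li+-activated aldehyde 14 through a closed chair-like array (C2''–C3'' bond), and the lithium aldolate then displaces the catalyst from the acyl carbon in a 4-exo-trig lactonisation (acyl C4''–O bond). The closest known reaction is the alkaloid/lithium salt-catalysed acyl halide–aldehyde cyclocondensation (formal [2+2]) of alkylketenes with aromatic aldehydes, which gives cis-3,4-disubstituted oxetan-2-ones; the present ketene differs in its β-branching. C3'' (R) is fixed by the enolate face that the quinine skeleton leaves open, and C2'' (R) follows from the Z enolate with the aryl group equatorial in the chair, giving the syn aldolate and hence the cis lactone. The step needs catalyst control over the resident C3 centre, ketene formation faster than loss of the C3 proton or O-acylation of the C4 carbonyl, and a lactone that does not ionise at C2''. The first is expected because the enolate is bound to the bulky chiral ammonium group, and the second is served by the tertiary, hindered C3–H, the weak hindered base, the low temperature and the slow addition of 12 to excess 14. The third is secured by the two bromines, which twist the benzyloxy group out of conjugation and withdraw inductively, so that 14 is more electrophilic and benzylic C–O heterolysis or decarboxylation of 16 is disfavoured.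

Step 9
Reactants: 16 (3R,4R)-4-[4-(benzyloxy)-3,5-dibromophenyl]-3-[(2R,3S)-5,7-bis(benzyloxy)-2-(4-methoxyphenyl)-4-oxochroman-3-yl]oxetan-2-one
Product: 17 allyl (2R,3R)-3-[4-(benzyloxy)-3,5-dibromophenyl]-2-[(2R,3S)-5,7-bis(benzyloxy)-2-(4-methoxyphenyl)-4-oxochroman-3-yl]-3-hydroxypropanoate
Conditions: CH2=CHCH2OH (10 equiv), LiOCH2CH=CH2 (0.2 equiv), THF, −40 to −10 °C; AcOH quench
Reagents that add atoms: allyl alcohol, C=CCO
Why: Alkoxide-catalysed alcoholysis of the strained lactone proceeds by acyl C–O cleavage (addition–elimination), so C2''–O and both new centres are untouched, and the protic medium at low temperature protonates the aldolate before retro-aldol cleavage or opening of ring C can compete.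

Step 10
Reactants: 18 phloroglucinol
Product: 19 3,5-bis(benzyloxy)phenol
Conditions: BnBr (2.0 equiv), K2CO3 (2.0 equiv), DMF, rt; chromatography
Reagents that add atoms: benzyl bromide, BrCc1ccccc1
Why: Statistical Williamson etherification of a threefold symmetric triol, from which the dibenzyl ether is separated from the mono- and tribenzyl ethers.

Step 11
Reactants: 19 3,5-bis(benzyloxy)phenol
Product: 20 3,5-bis(benzyloxy)-2-bromophenol
Conditions: NBS (1.0 equiv), CH2Cl2, −78 to 0 °C
Reagents that add atoms: N-bromosuccinimide, O=C1CCC(=O)N1Br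
Why: Electrophilic aromatic bromination should occur ortho to the hydroxyl and para to a benzyloxy group rather than at the position flanked by both benzyloxy groups.

Step 12
Reactants: 20 3,5-bis(benzyloxy)-2-bromophenol
Product: 23 3,5-bis(benzyloxy)-2-(trimethylsilyl)phenyl trifluoromethanesulfonate, via silyl ether 21 (not isolated), via lithium phenolate 22 (not isolated)
Conditions: (Me3Si)2NH, THF, 65 °C; evaporate; n-BuLi (1.1 equiv), THF, −78 °C; Tf2O (1.2 equiv), −78 to 0 °C
Reagents that add atoms: hexamethyldisilazane, C[Si](C)(C)N[Si](C)(C)C; trifluoromethanesulfonic anhydride, O=S(=O)(OS(=O)(=O)C(F)(F)F)C(F)(F)F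
Why: Standard entry to o-silylaryl triflates by O-silylation, bromine–lithium exchange, retro-Brook O-to-C silyl shift and triflation of the phenolate, with the exchange at −78 °C outrunning metalation of the benzyl ethers.

Step 13
Reactants: 17 allyl (2R,3R)-3-[4-(benzyloxy)-3,5-dibromophenyl]-2-[(2R,3S)-5,7-bis(benzyloxy)-2-(4-methoxyphenyl)-4-oxochroman-3-yl]-3-hydroxypropanoate; 23 3,5-bis(benzyloxy)-2-(trimethylsilyl)phenyl trifluoromethanesulfonate
Product: 25 allyl (2R,3R)-3-[4-(benzyloxy)-3,5-dibromophenyl]-3-[3,5-bis(benzyloxy)phenoxy]-2-[(2R,3S)-5,7-bis(benzyloxy)-2-(4-methoxyphenyl)-4-oxochroman-3-yl]propanoate, via aryne 24 (not isolated)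
Conditions: 23 (2.5 equiv), KF (5 equiv), 18-crown-6 (5 equiv), THF, −20 to 0 °C
Reagents that add atoms: none
Why: Fluoride-induced 1,2-elimination gives the aryne, and O–H insertion of an aliphatic alcohol follows, in which the benzyloxy group next to the triple bond directs oxygen to the distal aryne carbon and the carbanion beside it takes the proton, giving the symmetric 3,5-bis(benzyloxy)phenyl ether with retention at C2'' because its C–O bond is never broken.

Step 14
Reactants: 25 allyl (2R,3R)-3-[4-(benzyloxy)-3,5-dibromophenyl]-3-[3,5-bis(benzyloxy)phenoxy]-2-[(2R,3S)-5,7-bis(benzyloxy)-2-(4-methoxyphenyl)-4-oxochroman-3-yl]propanoate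
Product: 26 (2R,3R)-3-[4-(benzyloxy)-3,5-dibromophenyl]-3-[3,5-bis(benzyloxy)phenoxy]-2-[(2R,3S)-5,7-bis(benzyloxy)-2-(4-methoxyphenyl)-4-oxochroman-3-yl]propanoic acid
Conditions: Pd(PPh3)4 (5 mol %), morpholine (5 equiv), THF, rt; dilute citric acid work-up
Reagents that add atoms: none
Why: Tsuji–Trost deallylation with zerovalent palladium frees the acid under near-neutral conditions, which avoids the β-elimination of aryloxide and the C3'' epimerisation that saponification would risk, and the aryl bromides should be inert at room temperature.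

Step 15
Reactants: 26 (2R,3R)-3-[4-(benzyloxy)-3,5-dibromophenyl]-3-[3,5-bis(benzyloxy)phenoxy]-2-[(2R,3S)-5,7-bis(benzyloxy)-2-(4-methoxyphenyl)-4-oxochroman-3-yl]propanoic acid
Product: 28 (2R,3S,2''R,3''R)-5,7,5'',7''-tetrakis(benzyloxy)-2''-[4-(benzyloxy)-3,5-dibromophenyl]-2-(4-methoxyphenyl)-3,3''-bichroman-4,4''-dione, via mixed anhydride 27 (not isolated)
Conditions: (CF3CO)2O (2 equiv), CH2Cl2, −10 to 0 °C; aq. NaHCO3 quench
Reagents that add atoms: none
Why: Intramolecular Friedel–Crafts acylation of a phloroglucinol-type ring by the mixed trifluoroacetic anhydride closes the six-membered ring C'' at either of two equivalent ortho positions, the standard closure of 3-aryl-3-aryloxypropanoic acids to 5,7-dialkoxyflavanones, while cold base-free conditions should not enolise C3'' and the electron-poor dibromoaryl group blocks ionisation at C2''.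

Step 16
Reactants: 28 (2R,3S,2''R,3''R)-5,7,5'',7''-tetrakis(benzyloxy)-2''-[4-(benzyloxy)-3,5-dibromophenyl]-2-(4-methoxyphenyl)-3,3''-bichroman-4,4''-dione
Product: 29 sikokianin B
Conditions: H2 (1 atm), 10% Pd/C, NaOAc (2.5 equiv), AcOH (2.5 equiv), EtOAc/MeOH 1:1, rt
Reagents that add atoms: none
Why: Heterogeneous hydrogenolysis cleaves the five benzyl ethers and hydrodehalogenates both C–Br bonds in one operation, in a buffered medium in which C3'' should not enolise and ring C'' should not open through a quinone methide, so no stereocentre is affected.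

Compound list
1 | 2',4',6'-trihydroxyacetophenone | CC(=O)c1c(O)cc(O)cc1O | starting material
2 | 1-[2,4-bis(benzyloxy)-6-hydroxyphenyl]ethanone | CC(=O)c1c(O)cc(OCc2ccccc2)cc1OCc1ccccc1 | intermediate
3 | (E)-1-[2,4-bis(benzyloxy)-6-hydroxyphenyl]-3-(dimethylamino)prop-2-en-1-one | CN(C)/C=C/C(=O)c1c(O)cc(OCc2ccccc2)cc1OCc1ccccc1 | intermediate
4 | 5,7-bis(benzyloxy)-4H-chromen-4-one | O=c1ccoc2cc(OCc3ccccc3)cc(OCc3ccccc3)c12 | intermediate
5 | 4-methoxyphenylboronic acid | COc1ccc(B(O)O)cc1 | starting material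
6 | (2R)-5,7-bis(benzyloxy)-2-(4-methoxyphenyl)chroman-4-one | COc1ccc([C@@H]2Oc3cc(OCc4ccccc4)cc(OCc4ccccc4)c3C(=O)C2)cc1 | intermediate
7 | (2R)-5,7-bis(benzyloxy)-4-[(tert-butyldimethylsilyl)oxy]-2-(4-methoxyphenyl)-2H-chromene | COc1ccc([C@@H]2Oc3cc(OCc4ccccc4)cc(OCc4ccccc4)c3C(O[Si](C)(C)C(C)(C)C)=C2)cc1 | intermediate
8 | tert-butyl diazoacetate | CC(C)(C)OC(=O)C=[N+]=[N-] | starting material
9 | tert-butyl (2R)-5,7-bis(benzyloxy)-7b-[(tert-butyldimethylsilyl)oxy]-2-(4-methoxyphenyl)-1,1a,2,7b-tetrahydrocyclopropa[c]chromene-1-carboxylate, three-membered ring anti to the aryl group, epimers at the ester-bearing carbon | COc1ccc([C@@H]2Oc3cc(OCc4ccccc4)cc(OCc4ccccc4)c3[C@@]3(O[Si](C)(C)C(C)(C)C)C(C(=O)OC(C)(C)C)[C@@H]23)cc1 | intermediate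
10 | tert-butyl [(2R,3S)-5,7-bis(benzyloxy)-2-(4-methoxyphenyl)-4-oxochroman-3-yl]acetate | COc1ccc([C@@H]2Oc3cc(OCc4ccccc4)cc(OCc4ccccc4)c3C(=O)[C@H]2CC(=O)OC(C)(C)C)cc1 | intermediate
11 | [(2R,3S)-5,7-bis(benzyloxy)-2-(4-methoxyphenyl)-4-oxochroman-3-yl]acetic acid | COc1ccc([C@@H]2Oc3cc(OCc4ccccc4)cc(OCc4ccccc4)c3C(=O)[C@H]2CC(=O)O)cc1 | intermediate
12 | [(2R,3S)-5,7-bis(benzyloxy)-2-(4-methoxyphenyl)-4-oxochroman-3-yl]acetyl chloride | COc1ccc([C@@H]2Oc3cc(OCc4ccccc4)cc(OCc4ccccc4)c3C(=O)[C@H]2CC(Cl)=O)cc1 | intermediate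
13 | 3,5-dibromo-4-hydroxybenzaldehyde | O=Cc1cc(Br)c(O)c(Br)c1 | starting material
14 | 4-(benzyloxy)-3,5-dibromobenzaldehyde | O=Cc1cc(Br)c(OCc2ccccc2)c(Br)c1 | intermediate
15 | (2R,3S)-5,7-bis(benzyloxy)-2-(4-methoxyphenyl)-3-(2-oxoethenyl)chroman-4-one (ketene) | COc1ccc([C@@H]2Oc3cc(OCc4ccccc4)cc(OCc4ccccc4)c3C(=O)[C@H]2C=C=O)cc1 | intermediate
16 | (3R,4R)-4-[4-(benzyloxy)-3,5-dibromophenyl]-3-[(2R,3S)-5,7-bis(benzyloxy)-2-(4-methoxyphenyl)-4-oxochroman-3-yl]oxetan-2-one (cis) | COc1ccc([C@@H]2Oc3cc(OCc4ccccc4)cc(OCc4ccccc4)c3C(=O)[C@H]2[C@H]2C(=O)O[C@H]2c2cc(Br)c(OCc3ccccc3)c(Br)c2)cc1 | intermediate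
17 | allyl (2R,3R)-3-[4-(benzyloxy)-3,5-dibromophenyl]-2-[(2R,3S)-5,7-bis(benzyloxy)-2-(4-methoxyphenyl)-4-oxochroman-3-yl]-3-hydroxypropanoate | COc1ccc([C@@H]2Oc3cc(OCc4ccccc4)cc(OCc4ccccc4)c3C(=O)[C@H]2[C@@H](C(=O)OCC=C)[C@@H](O)c2cc(Br)c(OCc3ccccc3)c(Br)c2)cc1 | intermediate
18 | phloroglucinol | Oc1cc(O)cc(O)c1 | starting material
19 | 3,5-bis(benzyloxy)phenol | Oc1cc(OCc2ccccc2)cc(OCc2ccccc2)c1 | intermediate
20 | 3,5-bis(benzyloxy)-2-bromophenol | Oc1cc(OCc2ccccc2)cc(OCc2ccccc2)c1Br | intermediate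
21 | [3,5-bis(benzyloxy)-2-bromophenoxy]trimethylsilane | C[Si](C)(C)Oc1cc(OCc2ccccc2)cc(OCc2ccccc2)c1Br | intermediate
22 | lithium 3,5-bis(benzyloxy)-2-(trimethylsilyl)phenolate | [Li+].[O-]c1cc(OCc2ccccc2)cc(OCc2ccccc2)c1[Si](C)(C)C | intermediate
23 | 3,5-bis(benzyloxy)-2-(trimethylsilyl)phenyl trifluoromethanesulfonate | C[Si](C)(C)c1c(OCc2ccccc2)cc(OCc2ccccc2)cc1OS(=O)(=O)C(F)(F)F | intermediate
24 | 3,5-bis(benzyloxy)benzyne | C1#CC(OCc2ccccc2)=CC(OCc2ccccc2)=C1 | intermediate
25 | allyl (2R,3R)-3-[4-(benzyloxy)-3,5-dibromophenyl]-3-[3,5-bis(benzyloxy)phenoxy]-2-[(2R,3S)-5,7-bis(benzyloxy)-2-(4-methoxyphenyl)-4-oxochroman-3-yl]propanoate | COc1ccc([C@@H]2Oc3cc(OCc4ccccc4)cc(OCc4ccccc4)c3C(=O)[C@H]2[C@@H](C(=O)OCC=C)[C@@H](Oc2cc(OCc3ccccc3)cc(OCc3ccccc3)c2)c2cc(Br)c(OCc3ccccc3)c(Br)c2)cc1 | intermediate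
26 | (2R,3R)-3-[4-(benzyloxy)-3,5-dibromophenyl]-3-[3,5-bis(benzyloxy)phenoxy]-2-[(2R,3S)-5,7-bis(benzyloxy)-2-(4-methoxyphenyl)-4-oxochroman-3-yl]propanoic acid | COc1ccc([C@@H]2Oc3cc(OCc4ccccc4)cc(OCc4ccccc4)c3C(=O)[C@H]2[C@@H](C(=O)O)[C@@H](Oc2cc(OCc3ccccc3)cc(OCc3ccccc3)c2)c2cc(Br)c(OCc3ccccc3)c(Br)c2)cc1 | intermediate
27 | mixed anhydride of 26 and trifluoroacetic acid | COc1ccc([C@@H]2Oc3cc(OCc4ccccc4)cc(OCc4ccccc4)c3C(=O)[C@H]2[C@@H](C(=O)OC(=O)C(F)(F)F)[C@@H](Oc2cc(OCc3ccccc3)cc(OCc3ccccc3)c2)c2cc(Br)c(OCc3ccccc3)c(Br)c2)cc1 | intermediate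
28 | (2R,3S,2''R,3''R)-5,7,5'',7''-tetrakis(benzyloxy)-2''-[4-(benzyloxy)-3,5-dibromophenyl]-2-(4-methoxyphenyl)-3,3''-bichroman-4,4''-dione (2,3-trans, 2'',3''-cis) | COc1ccc([C@@H]2Oc3cc(OCc4ccccc4)cc(OCc4ccccc4)c3C(=O)[C@H]2[C@H]2C(=O)c3c(OCc4ccccc4)cc(OCc4ccccc4)cc3O[C@H]2c2cc(Br)c(OCc3ccccc3)c(Br)c2)cc1 | intermediate
29 | sikokianin B | COc1ccc([C@@H]2Oc3cc(O)cc(O)c3C(=O)[C@H]2[C@H]2C(=O)c3c(O)cc(O)cc3O[C@H]2c2ccc(O)cc2)cc1 | target

Total step count: 16. Longest linear sequence: 12 (steps 1–6, 8, 9, 13–16).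

Steps most likely to fail

Step 8. The acyl chloride may be lost through attack of the C4 carbonyl oxygen on the activated acyl group followed by loss of the C3 proton. The hindered ketene may also dimerise or react sluggishly, and the resident C3 centre may erode the facial selectivity imposed by the catalyst. The fallback forms the same two bonds stepwise, setting out from 11 and returning at 16. Acid 11 would be coupled (PivCl, Et3N, LiCl, (R)-4-benzyloxazolidin-2-one, THF) to the N-acyl oxazolidinone F1. An Evans syn aldol reaction (Bu2BOTf, iPr2NEt, CH2Cl2, −78 °C, then 14) would give the syn aldol adduct F2, with the auxiliary setting both centres. LiOH/H2O2 (THF/H2O, 0 °C) would release the β-hydroxy acid F3. Carboxyl activation with PhSO2Cl in pyridine at 0 °C would then close the cis lactone 16 with retention at the carbinol carbon.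

Step 13. The crowded carbinol may intercept the aryne too slowly, so that the aryne is consumed by fluoride or solvent. The basicity of fluoride may also trigger retro-aldol cleavage or β-elimination in ring C. The fallback sets out from 17 and returns at 25; it replaces the aryne by a neutral copper-catalysed aryl transfer from bismuth, which also keeps the C2''–O bond. Commercial 1-bromo-3,5-bis(benzyloxy)benzene would be converted (Mg, THF; BiCl3) into tris[3,5-bis(benzyloxy)phenyl]bismuthane F4. Oxidation with PhI(OAc)2 in CH2Cl2 would give the triarylbismuth diacetate F5. Reaction of 17 with F5 and Cu(OAc)2 (10 mol %) in CH2Cl2 at rt would give 25.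

Step 5. The carbenoid may be diverted into ylide formation at benzyl ether oxygens or into addition to the electron-rich arenes. It may also attack the hindered enol ether slowly or with poor facial selectivity. The fallback sets out from 7 and returns at 11; it brings in the side chain as an allyl group under neutral conditions. Palladium-catalysed allylation of the enol silane (allyl methyl carbonate, Pd2(dba)3, dppe, THF, 65 °C) would give the trans 3-allylflavanone F6. Lemieux–Johnson cleavage (OsO4 cat., NaIO4, 2,6-lutidine, dioxane/H2O) would give the aldehyde F7. Pinnick oxidation (NaClO2, NaH2PO4, 2-methyl-2-butene, t-BuOH/H2O) would give 11.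

Further compounds
F1 | step 8 | (4R)-4-benzyl-3-{[(2R,3S)-5,7-bis(benzyloxy)-2-(4-methoxyphenyl)-4-oxochroman-3-yl]acetyl}oxazolidin-2-one | COc1ccc([C@@H]2Oc3cc(OCc4ccccc4)cc(OCc4ccccc4)c3C(=O)[C@H]2CC(=O)N2[C@H](Cc3ccccc3)COC2=O)cc1
F2 | step 8 | (4R)-4-benzyl-3-{(2R,3R)-3-[4-(benzyloxy)-3,5-dibromophenyl]-2-[(2R,3S)-5,7-bis(benzyloxy)-2-(4-methoxyphenyl)-4-oxochroman-3-yl]-3-hydroxypropanoyl}oxazolidin-2-one | COc1ccc([C@@H]2Oc3cc(OCc4ccccc4)cc(OCc4ccccc4)c3C(=O)[C@H]2[C@@H](C(=O)N2[C@H](Cc3ccccc3)COC2=O)[C@@H](O)c2cc(Br)c(OCc3ccccc3)c(Br)c2)cc1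
F3 | step 8 | (2R,3R)-3-[4-(benzyloxy)-3,5-dibromophenyl]-2-[(2R,3S)-5,7-bis(benzyloxy)-2-(4-methoxyphenyl)-4-oxochroman-3-yl]-3-hydroxypropanoic acid | COc1ccc([C@@H]2Oc3cc(OCc4ccccc4)cc(OCc4ccccc4)c3C(=O)[C@H]2[C@@H](C(=O)O)[C@@H](O)c2cc(Br)c(OCc3ccccc3)c(Br)c2)cc1
F4 | step 13 | tris[3,5-bis(benzyloxy)phenyl]bismuthane | [Bi](c1cc(OCc2ccccc2)cc(OCc2ccccc2)c1)(c1cc(OCc2ccccc2)cc(OCc2ccccc2)c1)c1cc(OCc2ccccc2)cc(OCc2ccccc2)c1
F5 | step 13 | tris[3,5-bis(benzyloxy)phenyl]bismuth diacetate | CC(=O)O[Bi](OC(C)=O)(c1cc(OCc2ccccc2)cc(OCc2ccccc2)c1)(c1cc(OCc2ccccc2)cc(OCc2ccccc2)c1)c1cc(OCc2ccccc2)cc(OCc2ccccc2)c1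
F6 | step 5 | (2R,3S)-3-allyl-5,7-bis(benzyloxy)-2-(4-methoxyphenyl)chroman-4-one | COc1ccc([C@@H]2Oc3cc(OCc4ccccc4)cc(OCc4ccccc4)c3C(=O)[C@H]2CC=C)cc1
F7 | step 5 | [(2R,3S)-5,7-bis(benzyloxy)-2-(4-methoxyphenyl)-4-oxochroman-3-yl]acetaldehyde | COc1ccc([C@@H]2Oc3cc(OCc4ccccc4)cc(OCc4ccccc4)c3C(=O)[C@H]2CC=O)cc1
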